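## Plan

- Carbon labels used below: C1 (CHOH), C2=C3(Me), C4 (CH–O–aroyl), C5H2, C6=C7(Me), C8H2, C9H2, C10H2, C11 (CMe2, bonded to C1).
- Retrosynthetic cuts, in order: the C4–O aroyl bond and the silyl groups; the ring bond C8–C9, which opens the only ring; the C6–O leaving group; C4–C5 (aldol); the C3–CHO oxidation level (allylic oxidation of a prenyl methyl); C1–C11 (reverse prenylation of prenal).
- Forward: a linear chain C9=C10–C11–C1–C2=C3–C4–C5–C6(O-phosphate)–C7=C8 is grown from prenal; the 11-membered ring closes in step 8; the 4-hydroxybenzoate is attached afterwards.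
- Enabling feature: in the ring, the allylic methylene C8 of the C6=C7(Me) alkene is tied through C9–C10 to the quaternary C11. The C8–C9 bond is therefore the bond of a formal ene adduct between an isopropenyl unit (C7=C8, leaving group on C6) and a vinyl group on C11 (C9=C10). Anti-Markovnikov hydrometalation of that vinyl group gives a C9 nucleophile for an SN2′ closure that also creates the (E)-C6=C7 bond from either C6 epimer.
- Stereochemistry: C1 (R) from a reagent-controlled reverse prenylation; C4 (R) from a reagent-controlled boron aldol (the wrong epimer is a separable diastereomer); C2=C3 (E) from oxidation of the (E)-methyl group; C6=C7 (E) from the stereoconvergent ring closure.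

Key step: step 8

Assumption (step 4): for a methyl ketone enolate, the boron chloride made from (+)-α-pinene is taken to direct attack to the Re face of the aldehyde; if the sense is the reverse, the reagent from (−)-α-pinene is used and nothing else changes.

## Route

Step 1
Reactants: 1 3-methylbut-2-enal; 2 3-methylbuta-1,2-diene
Product: 5 (4R)-3,3,6-trimethylhepta-1,5-dien-4-ol, via prenylborane 3 (not isolated), via borinate ester 4 (not isolated)
Conditions: 2, (−)-Ipc2BH [from (+)-α-pinene], THF, −25 °C; then 1, −78 °C; then NaOH, H2O2, 0 °C to rt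
Reagents that add atoms: none
Why: Brown allylboration with allyl transposition (reverse prenylation): the prenylborane formed by hydroboration of the allene should add through a chair transition state to the Si face of the enal, as dictated by the isopinocampheyl groups, which sets C1 as R.

Step 2
Reactants: 5 (4R)-3,3,6-trimethylhepta-1,5-dien-4-ol
Product: 6 tert-butyl(dimethyl){[(4R)-3,3,6-trimethylhepta-1,5-dien-4-yl]oxy}silane
Conditions: TBSOTf, 2,6-lutidine, CH2Cl2, 0 °C
Reagents that add atoms: tert-butyldimethylsilyl trifluoromethanesulfonate, CC(C)(C)[Si](C)(C)OS(=O)(=O)C(F)(F)F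
Why: Silylation with a silyl triflate should protect the hindered neopentyl-type allylic alcohol, which must stay masked until the last step.

Step 3
Reactants: 6 tert-butyl(dimethyl){[(4R)-3,3,6-trimethylhepta-1,5-dien-4-yl]oxy}silane
Product: 8 (2E,4R)-4-[(tert-butyldimethylsilyl)oxy]-2,5,5-trimethylhepta-2,6-dienal, via allylic alcohol 7 (not isolated)
Conditions: SeO2 (1.2 equiv), 1,4-dioxane, 80 °C
Reagents that add atoms: selenium dioxide, O=[Se]=O
Why: Riley allylic oxidation (ene reaction, then 2,3-sigmatropic shift) should take place at the (E)-methyl group of the trisubstituted alkene and run on to the aldehyde, which fixes C2=C3 as E; the vinyl group has no allylic hydrogen and is not touched.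

Step 4
Reactants: 8 (2E,4R)-4-[(tert-butyldimethylsilyl)oxy]-2,5,5-trimethylhepta-2,6-dienal; 9 3-methylbut-3-en-2-one
Product: 12 (5R,6E,8R)-8-[(tert-butyldimethylsilyl)oxy]-5-hydroxy-2,6,9,9-tetramethylundeca-1,6,10-trien-3-one, via enol borinate 10 (not isolated), via boron aldolate 11 (not isolated)
Conditions: 9, (−)-Ipc2BCl [from (+)-α-pinene], Et3N, Et2O, −78 to 0 °C; then 8, −78 to −20 °C; then H2O2, MeOH, pH 7 buffer, 0 °C
Reagents that add atoms: none
Why: Diisopinocampheylboron-mediated aldol reaction of a methyl ketone (Paterson aldol): the dienol borinate should add through a cyclic transition state to the Re face of the enal, setting C4 as R, and because C1 is already fixed the minor C4 epimer is a diastereomer that chromatography should remove.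

Step 5
Reactants: 12 (5R,6E,8R)-8-[(tert-butyldimethylsilyl)oxy]-5-hydroxy-2,6,9,9-tetramethylundeca-1,6,10-trien-3-one
Product: 13 (5R,6E,8R)-8-[(tert-butyldimethylsilyl)oxy]-2,6,9,9-tetramethyl-5-[(triethylsilyl)oxy]undeca-1,6,10-trien-3-one
Conditions: TESOTf, 2,6-lutidine, CH2Cl2, −78 °C
Reagents that add atoms: triethylsilyl trifluoromethanesulfonate, CC[Si](CC)(CC)OS(=O)(=O)C(F)(F)F
Why: Low-temperature silylation should avoid retro-aldol and β-elimination; a triethylsilyl ether is chosen because it cannot act as an allylic leaving group in step 8 and can later be removed beside the TBS ether.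

Step 6
Reactants: 13 (5R,6E,8R)-8-[(tert-butyldimethylsilyl)oxy]-2,6,9,9-tetramethyl-5-[(triethylsilyl)oxy]undeca-1,6,10-trien-3-one
Product: 14 (3RS,5R,6E,8R)-8-[(tert-butyldimethylsilyl)oxy]-2,6,9,9-tetramethyl-5-[(triethylsilyl)oxy]undeca-1,6,10-trien-3-ol (both C3 epimers)
Conditions: NaBH4, CeCl3·7H2O, MeOH, −78 °C
Reagents that add atoms: none
Why: Luche reduction should give clean 1,2-reduction of the isopropenyl ketone; the new carbinol configuration (C6 in the ring labels) is deliberately left uncontrolled because this carbon becomes sp2 in step 8.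

Step 7
Reactants: 14 (3RS,5R,6E,8R)-8-[(tert-butyldimethylsilyl)oxy]-2,6,9,9-tetramethyl-5-[(triethylsilyl)oxy]undeca-1,6,10-trien-3-ol
Product: 15 diethyl (3RS,5R,6E,8R)-8-[(tert-butyldimethylsilyl)oxy]-2,6,9,9-tetramethyl-5-[(triethylsilyl)oxy]undeca-1,6,10-trien-3-yl phosphate
Conditions: ClP(O)(OEt)2, pyridine, DMAP (cat.), CH2Cl2, 0 °C
Reagents that add atoms: diethyl chlorophosphate, CCOP(=O)(Cl)OCC
Why: Phosphorylation of the secondary allylic alcohol installs the leaving group required for copper-catalysed SN2′ substitution; the phosphate is used at once because such esters can undergo allylic transposition on storage.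

Step 8
Reactants: 15 diethyl (3RS,5R,6E,8R)-8-[(tert-butyldimethylsilyl)oxy]-2,6,9,9-tetramethyl-5-[(triethylsilyl)oxy]undeca-1,6,10-trien-3-yl phosphate
Product: 17 tert-butyl(dimethyl){[(1R,2E,4R,6E)-3,7,11,11-tetramethyl-4-[(triethylsilyl)oxy]cycloundeca-2,6-dien-1-yl]oxy}silane, via alkylzirconocene 16 (not isolated)
Conditions: Cp2Zr(H)Cl (1.2 equiv), CH2Cl2, rt, 20 min; then addition over 12 h to CuBr·SMe2 (20 mol %), THF, 40 °C, final concentration 1 mM
Reagents that add atoms: none
Why: Proposed new method: Cp2Zr(H)Cl should add only to the monosubstituted C9=C10 vinyl group (the 1,1-disubstituted C7=C8 and trisubstituted C2=C3 alkenes react far more slowly) and place zirconium on C9; transmetalation to copper then gives an alkylcopper that attacks the methylene carbon C8 anti to the C6 phosphate (oxidative addition to a γ-bound allyl species of trivalent copper, then reductive elimination), so that the C8–C9 bond forms while the double bond moves to C6=C7 and the phosphate leaves. The closest known reaction type is the intermolecular copper-catalysed SN2′ allylic alkylation of alkylzirconocenes (and of alkyl-9-BBN reagents) with allylic phosphates and chlorides; its use to close a medium ring is the untested part. The 11-membered carbocycle closes in the 11-endo-trig mode, the attacked C7=C8 bond becoming the ring bond C7–C8. No stereocentre is created; the C6=C7 geometry should be controlled by allylic strain in the transition state, where C5 turns away from the copper-bearing C8 and ends trans to it (E), and because C6 becomes sp2 both C6 epimers of 15 should converge on the same alkene. The step needs γ- over α-attack (favoured by the neutral alkylcopper and the unhindered CH2 terminus), ring closure over oligomerisation (slow addition at high dilution) and a two-electron C9 nucleophile, since a C9 radical would close 5-exo onto C2=C3; the other allylic oxygen groups (on C1 and C4) are silyl ethers that cannot leave.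

Step 9
Reactants: 17 tert-butyl(dimethyl){[(1R,2E,4R,6E)-3,7,11,11-tetramethyl-4-[(triethylsilyl)oxy]cycloundeca-2,6-dien-1-yl]oxy}silane
Product: 18 (1R,2E,4R,9E)-4-[(tert-butyldimethylsilyl)oxy]-2,5,5,9-tetramethylcycloundeca-2,9-dien-1-ol
Conditions: PPTS, MeOH–CH2Cl2, 0 °C
Reagents that add atoms: none
Why: Mild acid-catalysed methanolysis should cleave the less hindered triethylsilyl ether selectively and leave the neopentyl-type TBS ether in place.

Step 10
Reactants: 18 (1R,2E,4R,9E)-4-[(tert-butyldimethylsilyl)oxy]-2,5,5,9-tetramethylcycloundeca-2,9-dien-1-ol; 19 4-[(tert-butyldimethylsilyl)oxy]benzoic acid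
Product: 20 (1R,2E,4R,9E)-4-[(tert-butyldimethylsilyl)oxy]-2,5,5,9-tetramethylcycloundeca-2,9-dien-1-yl 4-[(tert-butyldimethylsilyl)oxy]benzoate
Conditions: DCC, DMAP, CH2Cl2, rt
Reagents that add atoms: none
Why: Steglich esterification should acylate the allylic hydroxyl with retention of configuration, the phenol being masked to prevent self-acylation.

Step 11
Reactants: 20 (1R,2E,4R,9E)-4-[(tert-butyldimethylsilyl)oxy]-2,5,5,9-tetramethylcycloundeca-2,9-dien-1-yl 4-[(tert-butyldimethylsilyl)oxy]benzoate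
Product: 21 (1R,2E,4R,9E)-4-hydroxy-2,5,5,9-tetramethylcycloundeca-2,9-dien-1-yl 4-hydroxybenzoate
Conditions: Bu4NF, AcOH, THF, 0 to 40 °C
Reagents that add atoms: none
Why: Fluoride should cleave the aryl and the alkyl silyl ether in one operation, and the acetic acid buffer protects the benzoate from basic cleavage; acyl migration to the C1 hydroxyl is not possible across the (E)-alkene.

## Compound list

1 | 3-methylbut-2-enal | CC(C)=CC=O | starting material
2 | 3-methylbuta-1,2-diene | CC(C)=C=C | starting material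
3 | (3-methylbut-2-en-1-yl)bis(isopinocampheyl)borane, isopinocampheyl groups from (+)-α-pinene | CC(C)=CCB([C@@H]1C[C@@H]2C[C@H]([C@H]1C)C2(C)C)[C@@H]1C[C@@H]2C[C@H]([C@H]1C)C2(C)C | intermediate
4 | bis(isopinocampheyl)borinic ester of 5 | CC(C)=C[C@@H](OB([C@@H]1C[C@@H]2C[C@H]([C@H]1C)C2(C)C)[C@@H]1C[C@@H]2C[C@H]([C@H]1C)C2(C)C)C(C)(C)C=C | intermediate
5 | (4R)-3,3,6-trimethylhepta-1,5-dien-4-ol | CC(C)=C[C@@H](O)C(C)(C)C=C | intermediate
6 | tert-butyl(dimethyl){[(4R)-3,3,6-trimethylhepta-1,5-dien-4-yl]oxy}silane | CC(C)=C[C@@H](O[Si](C)(C)C(C)(C)C)C(C)(C)C=C | intermediate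
7 | (2E,4R)-4-[(tert-butyldimethylsilyl)oxy]-2,5,5-trimethylhepta-2,6-dien-1-ol | OC/C(C)=C/[C@@H](O[Si](C)(C)C(C)(C)C)C(C)(C)C=C | intermediate
8 | (2E,4R)-4-[(tert-butyldimethylsilyl)oxy]-2,5,5-trimethylhepta-2,6-dienal | O=C/C(C)=C/[C@@H](O[Si](C)(C)C(C)(C)C)C(C)(C)C=C | intermediate
9 | 3-methylbut-3-en-2-one | CC(=O)C(C)=C | starting material
10 | 3-methylbuta-1,3-dien-2-yl bis(isopinocampheyl)borinate, isopinocampheyl groups from (+)-α-pinene | C=C(OB([C@@H]1C[C@@H]2C[C@H]([C@H]1C)C2(C)C)[C@@H]1C[C@@H]2C[C@H]([C@H]1C)C2(C)C)C(C)=C | intermediate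
11 | bis(isopinocampheyl)borinic ester of 12 at the C5 oxygen | C=C(C)C(=O)C[C@@H](OB([C@@H]1C[C@@H]2C[C@H]([C@H]1C)C2(C)C)[C@@H]1C[C@@H]2C[C@H]([C@H]1C)C2(C)C)/C(C)=C/[C@@H](O[Si](C)(C)C(C)(C)C)C(C)(C)C=C | intermediate
12 | (5R,6E,8R)-8-[(tert-butyldimethylsilyl)oxy]-5-hydroxy-2,6,9,9-tetramethylundeca-1,6,10-trien-3-one | C=C(C)C(=O)C[C@@H](O)/C(C)=C/[C@@H](O[Si](C)(C)C(C)(C)C)C(C)(C)C=C | intermediate
13 | (5R,6E,8R)-8-[(tert-butyldimethylsilyl)oxy]-2,6,9,9-tetramethyl-5-[(triethylsilyl)oxy]undeca-1,6,10-trien-3-one | C=C(C)C(=O)C[C@@H](O[Si](CC)(CC)CC)/C(C)=C/[C@@H](O[Si](C)(C)C(C)(C)C)C(C)(C)C=C | intermediate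
14 | (3RS,5R,6E,8R)-8-[(tert-butyldimethylsilyl)oxy]-2,6,9,9-tetramethyl-5-[(triethylsilyl)oxy]undeca-1,6,10-trien-3-ol, both C3 epimers | C=C(C)C(O)C[C@@H](O[Si](CC)(CC)CC)/C(C)=C/[C@@H](O[Si](C)(C)C(C)(C)C)C(C)(C)C=C | intermediate
15 | diethyl (3RS,5R,6E,8R)-8-[(tert-butyldimethylsilyl)oxy]-2,6,9,9-tetramethyl-5-[(triethylsilyl)oxy]undeca-1,6,10-trien-3-yl phosphate | C=C(C)C(OP(=O)(OCC)OCC)C[C@@H](O[Si](CC)(CC)CC)/C(C)=C/[C@@H](O[Si](C)(C)C(C)(C)C)C(C)(C)C=C | intermediate
16 | alkylzirconocene chloride of 15: the terminal vinyl group converted into CH2CH2–ZrCp2Cl | C=C(C)C(OP(=O)(OCC)OCC)C[C@@H](O[Si](CC)(CC)CC)/C(C)=C/[C@@H](O[Si](C)(C)C(C)(C)C)C(C)(C)CC[Zr](Cl)(C1C=CC=C1)C1C=CC=C1 | intermediate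
17 | tert-butyl(dimethyl){[(1R,2E,4R,6E)-3,7,11,11-tetramethyl-4-[(triethylsilyl)oxy]cycloundeca-2,6-dien-1-yl]oxy}silane | C/C1=C\C[C@@H](O[Si](CC)(CC)CC)/C(C)=C/[C@@H](O[Si](C)(C)C(C)(C)C)C(C)(C)CCC1 | intermediate
18 | (1R,2E,4R,9E)-4-[(tert-butyldimethylsilyl)oxy]-2,5,5,9-tetramethylcycloundeca-2,9-dien-1-ol | C/C1=C\C[C@@H](O)/C(C)=C/[C@@H](O[Si](C)(C)C(C)(C)C)C(C)(C)CCC1 | intermediate
19 | 4-[(tert-butyldimethylsilyl)oxy]benzoic acid | CC(C)(C)[Si](C)(C)Oc1ccc(cc1)C(=O)O | starting material
20 | (1R,2E,4R,9E)-4-[(tert-butyldimethylsilyl)oxy]-2,5,5,9-tetramethylcycloundeca-2,9-dien-1-yl 4-[(tert-butyldimethylsilyl)oxy]benzoate | C/C1=C\C[C@@H](OC(=O)c2ccc(O[Si](C)(C)C(C)(C)C)cc2)/C(C)=C/[C@@H](O[Si](C)(C)C(C)(C)C)C(C)(C)CCC1 | intermediate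
21 | (1R,2E,4R,9E)-4-hydroxy-2,5,5,9-tetramethylcycloundeca-2,9-dien-1-yl 4-hydroxybenzoate | C/C1=C\C[C@@H](OC(=O)c2ccc(O)cc2)/C(C)=C/[C@@H](O)C(C)(C)CCC1 | target

## Step count and risks

Total steps: 11. Longest linear sequence: 11 steps (from 1 to 21).

**Step 8 (ring closure).** What may go wrong: oligomerisation may outrun the medium-ring closure, the alkylcopper may decompose before it cyclises, or one C6 epimer may close with poor control of the alkene geometry. The fallback uses known chemistry, sets out from 14 and returns at 17.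
- Hydrozirconation of 14 with Cp2Zr(H)Cl (2.2 equiv, the first equivalent being consumed by the hydroxyl) and iodinolysis with I2 should give the primary iodide F1.
- PhSO2Na in DMF should give the sulfone F2.
- SOCl2 in Et2O should transpose the allylic alcohol to the (E)-configured primary allylic chloride F3 (SNi′, both carbinol epimers converging).
- KN(SiMe3)2 in THF at high dilution should close the ring by intramolecular alkylation of the sulfonyl carbanion, a known type of medium- and large-ring closure, to give the cyclic sulfone F4.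
- Sodium amalgam (Na/Hg) with Na2HPO4 in MeOH should remove the sulfonyl group and give 17.

**Step 4 (aldol).** What may go wrong: poor facial selectivity of the reagent-controlled aldol addition, or the opposite sense of induction. The fallback sets out from 8 (with 9) and returns at 18; it moves control of C4 from the aldol to a late reduction.
- The aldol is run without chiral control (c-Hex2BCl, Et3N) to give the aldol as a mixture of carbinol epimers F5.
- The mixture is carried through the conditions of steps 5 to 9, none of which depends on this centre: the silyl ether mixture F6, the allylic alcohol mixture F7, the phosphate mixture F8, the ring-closed silyl ether mixture F9 and the ring alcohol mixture F10.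
- Dess–Martin periodinane (NaHCO3, CH2Cl2) should then give the macrocyclic enone F11.
- Corey–Bakshi–Shibata reduction with the (S)-Me-oxazaborolidine and BH3·SMe2, the alkenyl group acting as the large substituent, should deliver the (R)-carbinol 18 from both epimers.

**Step 3 (allylic oxidation).** What may go wrong: a sluggish ene reaction at the hindered alkene, with over-oxidation or loss of the silyl ether under the hot acidic conditions. The fallback sets out from 6 and returns at 8.
- mCPBA (NaHCO3, CH2Cl2, 0 °C) should epoxidise only the electron-rich trisubstituted alkene and give the epoxide F12.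
- H5IO6 in Et2O should cleave it to the α-silyloxy aldehyde F13.
- Wittig reaction with Ph3P=C(Me)CHO in toluene at 90 °C should give the (E)-enal 8.

## Further compounds

F1 | step 8 | (5R,6E,8R)-8-[(tert-butyldimethylsilyl)oxy]-11-iodo-2,6,9,9-tetramethyl-5-[(triethylsilyl)oxy]undeca-1,6-dien-3-ol, C3 epimers | C=C(C)C(O)C[C@@H](O[Si](CC)(CC)CC)/C(C)=C/[C@@H](O[Si](C)(C)C(C)(C)C)C(C)(C)CCI
F2 | step 8 | (5R,6E,8R)-11-(benzenesulfonyl)-8-[(tert-butyldimethylsilyl)oxy]-2,6,9,9-tetramethyl-5-[(triethylsilyl)oxy]undeca-1,6-dien-3-ol, C3 epimers | C=C(C)C(O)C[C@@H](O[Si](CC)(CC)CC)/C(C)=C/[C@@H](O[Si](C)(C)C(C)(C)C)C(C)(C)CCS(=O)(=O)c1ccccc1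
F3 | step 8 | (2E,5R,6E,8R)-11-(benzenesulfonyl)-8-[(tert-butyldimethylsilyl)oxy]-1-chloro-2,6,9,9-tetramethyl-5-[(triethylsilyl)oxy]undeca-2,6-diene | ClC/C(C)=C/C[C@@H](O[Si](CC)(CC)CC)/C(C)=C/[C@@H](O[Si](C)(C)C(C)(C)C)C(C)(C)CCS(=O)(=O)c1ccccc1
F4 | step 8 | tert-butyl(dimethyl){[(1R,2E,4R,6E)-9-(benzenesulfonyl)-3,7,11,11-tetramethyl-4-[(triethylsilyl)oxy]cycloundeca-2,6-dien-1-yl]oxy}silane, C9 epimers | C/C1=C\C[C@@H](O[Si](CC)(CC)CC)/C(C)=C/[C@@H](O[Si](C)(C)C(C)(C)C)C(C)(C)CC(S(=O)(=O)c2ccccc2)C1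
F5 | step 4 | (5RS,6E,8R)-8-[(tert-butyldimethylsilyl)oxy]-5-hydroxy-2,6,9,9-tetramethylundeca-1,6,10-trien-3-one | C=C(C)C(=O)CC(O)/C(C)=C/[C@@H](O[Si](C)(C)C(C)(C)C)C(C)(C)C=C
F6 | step 4 | (5RS,6E,8R)-8-[(tert-butyldimethylsilyl)oxy]-2,6,9,9-tetramethyl-5-[(triethylsilyl)oxy]undeca-1,6,10-trien-3-one | C=C(C)C(=O)CC(O[Si](CC)(CC)CC)/C(C)=C/[C@@H](O[Si](C)(C)C(C)(C)C)C(C)(C)C=C
F7 | step 4 | (3RS,5RS,6E,8R)-8-[(tert-butyldimethylsilyl)oxy]-2,6,9,9-tetramethyl-5-[(triethylsilyl)oxy]undeca-1,6,10-trien-3-ol | C=C(C)C(O)CC(O[Si](CC)(CC)CC)/C(C)=C/[C@@H](O[Si](C)(C)C(C)(C)C)C(C)(C)C=C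
F8 | step 4 | diethyl (3RS,5RS,6E,8R)-8-[(tert-butyldimethylsilyl)oxy]-2,6,9,9-tetramethyl-5-[(triethylsilyl)oxy]undeca-1,6,10-trien-3-yl phosphate | C=C(C)C(OP(=O)(OCC)OCC)CC(O[Si](CC)(CC)CC)/C(C)=C/[C@@H](O[Si](C)(C)C(C)(C)C)C(C)(C)C=C
F9 | step 4 | tert-butyl(dimethyl){[(1R,2E,4RS,6E)-3,7,11,11-tetramethyl-4-[(triethylsilyl)oxy]cycloundeca-2,6-dien-1-yl]oxy}silane | C/C1=C\CC(O[Si](CC)(CC)CC)/C(C)=C/[C@@H](O[Si](C)(C)C(C)(C)C)C(C)(C)CCC1
F10 | step 4 | (1RS,2E,4R,9E)-4-[(tert-butyldimethylsilyl)oxy]-2,5,5,9-tetramethylcycloundeca-2,9-dien-1-ol | C/C1=C\CC(O)/C(C)=C/[C@@H](O[Si](C)(C)C(C)(C)C)C(C)(C)CCC1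
F11 | step 4 | (2E,4R,9E)-4-[(tert-butyldimethylsilyl)oxy]-2,5,5,9-tetramethylcycloundeca-2,9-dien-1-one | C/C1=C\CC(=O)/C(C)=C/[C@@H](O[Si](C)(C)C(C)(C)C)C(C)(C)CCC1
F12 | step 3 | tert-butyl{[(1S)-1-(3,3-dimethyloxiran-2-yl)-2,2-dimethylbut-3-en-1-yl]oxy}dimethylsilane, oxirane carbon as a mixture | CC1(C)OC1[C@@H](O[Si](C)(C)C(C)(C)C)C(C)(C)C=C
F13 | step 3 | (2S)-2-[(tert-butyldimethylsilyl)oxy]-3,3-dimethylpent-4-enal | O=C[C@@H](O[Si](C)(C)C(C)(C)C)C(C)(C)C=C
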